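The numbers were drawn at random within sensible limits; what happens was integrated by code.

The constants set two steps against each other on one charge: starting material joins the reagent to give the target, reversibly, with 0.00107 M⁻¹ s⁻¹, and two starting material pair to side product B with 0.00366 M⁻¹ s⁻¹.

the same everywhere: starting material 0.40 M; reagent 0.520 M; time 6.0 h
- north-east: temperature 40 °C
- south-west: temperature 10 °C
- north: temperature 25 °C

* which flask leads in amount of target, in percent of the starting material charged ("all alike" within 1.5 percentage points) (north-east / south-west / north / all alike)
* how much target is there at the end, in percent of the starting material charged: north-east
* how much target is there at the end, in percent of the starting material charged: south-west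
* how much target is there at the end, in percent of the starting material charged: north

- percentages count the starting material that a species holds: one side product B or side product C counts as two
- a step written with two of one species runs at k times the square of its concentration and takes two of it each time
- at 25 °C the constants are as listed, elsewhere as the activation energies and enthalpies make them

    starting material + reagent ⇌ target (K1 = 3.13 M⁻¹, k1 = 0.00107 M⁻¹ s⁻¹, Ea1 = 62.0 kJ mol⁻¹, ΔH1 = −9.00 kJ mol⁻¹)
    starting material → side product A (k2 = 3.28 × 10⁻⁵ s⁻¹, Ea2 = 105 kJ mol⁻¹)
    2 starting material → side product B (k3 = 0.00366 M⁻¹ s⁻¹, Ea3 = 77.0 kJ mol⁻¹)
    starting material + target → side product C (k4 = 4.39 × 10⁻⁴ M⁻¹ s⁻¹, Ea4 = 63.0 kJ mol⁻¹)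
    (constants at 25 °C)

Two chemists read these constants differently, and the north flask at 25 °C shows the difference plainly. The first sees a race whose winnings are kept. At the start the target step takes starting material at 0.190 of the pace of pairing, its share grows as the starting material thins, and summed over the whole charge the race leaves 34.9 % as target.

I hold that the target goes back. In the north flask step 1 comes to balance (a pre-equilibrium) in about 0.309 h, much less than the 6.0 h of the run. From then on, starting material and target form one pool. Taking the reagent at its charge, the free share, the part of the pool that stands as unbound starting material, is 1/(1 + K1 × reagent) = 0.381.

That free part pairs, and free meeting bound gives side product C. So the reciprocal of the pool, as a fraction of the charge, climbs steadily by 1.82 h⁻¹. I let pairing run unopposed during the balancing time, which leaves a pool of 23.5 %.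

By the end of the run the north pool is 6.83 %, of which the bound part makes 4.23 % target, far below the race figure. I have left out the loss to side product A, which takes 0.0449 h⁻¹ of the north pool, less than the 0.124 h⁻¹ of the pairing and side product C steps at that end point. For the other flasks I claim the order and give no number. South-west has the free share 0.336, smaller than north's, and pairing's activation energy exceeds that of step 1 by 15.0 kJ mol⁻¹, so south-west should lead and north-east come last.

The forecast names south-west, with 0.35 % for north-east, 16.5 % for south-west and 4 % for north, since “the target keeps returning to starting material and draining through side products B and A”.

The flasks end at 0.303 % in north-east, 16.6 % in south-west and 4.44 % in north, so south-west leads. North stands near my 4.23 % and far from the 34.9 % of the race view, and at 60.0 h it holds 0.112 %. The race view belongs to times short against the 0.309 h of the north flask, before the return counts.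

Read earlier, at 1.5 h, with amounts and temperature unchanged, the north flask is the neighbour. The same free share and the same climb give a pool of 15.5 % and target of 9.63 %. The reading is higher: it shows 12.6 % target beside 6.60 % starting material, so the bound part of the pool reads 65.6 %.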